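(All runs come from a simulation with constants of no real substance, noise included.)

1. The ratio of substrate lost to substrate turned into target was the number I wanted for these flasks, for what is asked is how much target stands at the end.

| setting | ash | oak | south-west | north-east |
|---|---|---|---|---|
| substrate | 0.010 M | 0.015 M | 0.020 M | 0.020 M |
| free enzyme | 0.0018 mol% | 0.0018 mol% | 0.0018 mol% | 0.0018 mol% |
| temperature | 26 °C | 34 °C | 37 °C | 22 °C |
| remark | run made earlier | run made earlier |  |  |
| time |  |  | 15 h | 15 h |

| run | time / h | target / % | substrate / % |
|---|---|---|---|
| ash | 2.50 | 95 | 0 |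
| ash | 6.00 | 96 | 0 |
| ash | 10.0 | 95 | 1 |
| ash | 15.0 | 97 | 2 |
| ash | 25.0 | 98 | 3 |
| ash | 30.0 | 97 | 0 |
| oak | 1.33 | 75 | 19 |
| oak | 4.00 | 91 | 1 |
| oak | 6.00 | 93 | 1 |
| oak | 10.0 | 92 | 0 |
| oak | 15.0 | 92 | 0 |
| oak | 20.0 | 90 | 0 |

(readings scatter by 1.5 percentage points)

1. which flask leads in amount of target, in percent of the substrate charged ("all alike" within 1.5 percentage points) (south-west / north-east / all alike)
2. how much target is there at the end, in percent of the substrate charged: south-west
3. how much target is there at the end, in percent of the substrate charged: north-east



2. At the last readings substrate stood at 0 % in the ash run and 0 % in the oak run, so the balance of substrate, the limiting reagent, had two exits: target, or loss. I therefore compared two rates, loss against target formation, the inverse of a selectivity factor.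

3. The ash run averaged 96.3 % target, a loss ratio of 0.0381. The oak run from 6.00 h on averaged 91.8 %, a ratio of 0.0899, larger than in the ash run.

4. Concentration changed along with temperature, but I assumed temperature carried the change and let the ratio grow exponentially with it. That gave the loss ratio of south-west at 37 °C, 0.124, and of north-east at 22 °C, 0.0248. If the substrate is consumed within 15 h, target is one over one plus the ratio, so I reckoned 89.0 % for south-west and 97.6 % for north-east, which leads.

5. The forecast named north-east, with 86 % for south-west and 95 % for north-east, on the ground that north-east is “cold, which favours selectivity and stability”. Its order is mine, though its numbers are lower than mine .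

6. The flask gave north-east as leader, with 89.4 % in south-west and 97.1 % in north-east.

    free enzyme → unfolded enzyme (k = 0.00449 h⁻¹, Ea = 217 kJ mol⁻¹)
    substrate + free enzyme → target + free enzyme, rate k2*[substrate]*[free enzyme]/(1 + ([substrate]/Km2)) (0.978 mM, k = 12100 M⁻¹ s⁻¹, Ea = 15.0 kJ mol⁻¹)
    substrate + target → side product (k = 4.32 M⁻¹ h⁻¹, Ea = 68.0 kJ mol⁻¹)
    free enzyme ⇌ dormant form (K = 0.834, k = 0.287 h⁻¹, Ea = 94.0 kJ mol⁻¹, ΔH = 2.00 kJ mol⁻¹)
    substrate → uncatalysed product (k = 0.0874 h⁻¹, Ea = 91.0 kJ mol⁻¹)
    (constants at 37 °C)

Starting from the ash run, changing only the temperature to that of south-west gave 90.4 % target, while changing only the amount of everything gave 95.9 %. South-west's own loss ratio came to 0.119, against my 0.124. A neighbour of south-west held 7.2 × 10⁻⁴ mol% of free enzyme, and as free enzyme stands in the equation of the target path and in neither equation by which substrate is lost, I scaled 0.124 by the loadings to 0.310, which gives 76.3 % target; that neighbour gave 75.4 %.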